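A direct plan would take 1,3,5-trimethoxybenzene A1, put in the two C-methyl groups by two rounds of lithiation and methylation, and iodinate to the aryl iodide A2. A2, CO and henicos-1-yne A3 would then be joined by a carbonylative Sonogashira coupling (PdCl2(PPh3)2) to the ynone A4. The triple bond would be masked as the diethylamino enone A5, and BBr3 demethylation with acid closure of ring C would finish.
Weakest steps:
(a) The decoration of ring A would cost three steps on a bought benzene ring, plus a separate alkyne synthesis, before any bond of the chromone is made.
(b) The carbonylative coupling would use an aryl iodide flanked by two methoxy groups. Oxidative addition and acyl transfer would be slow, CO pressure would be needed, and direct alkynylation would compete.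
(c) Three O-methyl groups would be carried from the first to the last step, the amine addition would build nothing, and excess BBr3 would be used on the fully assembled molecule.

**Retrosynthetic overview of the new route**

The skeleton is read as one poly-β-carbonyl chain C2–C3–C4–C4a–C8a–C8–C7–C6–C5 with oxygen on every second carbon. Ring A is a C-methylated phloroglucinol: O on C5, C7 and C8a, methyl on C6 and C8.
Key disconnection C4a–C5: a Claisen (Dieckmann-type) fold of keto ester 8 builds the whole aromatic ring A last. In 8 the carbonyl carbons C2, C4 and C8a are masked as a 4-pyranone.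
Second disconnection C8–C8a: a keto ester dianion displaces methanethiolate from pyranone 5, which is made from acyclic pieces (C2–C3, then O1–C8a).
Ring C is formed first and ring A second. There is no aryl halide, no CO and no O-protecting group, and both methyl groups arrive in a bought keto ester.
Ring A is symmetric about the C4a–C7 axis, so the pyranone oxygen is already O1 of the chromone.

Key step: step 4

Remark: keto ester 8 is carried forward as the mixture of its diastereomers and enol forms. The target has no stereocentre, so nothing has to be controlled.

**Route**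

Step 1
Reactants: 1 4,4-bis(methylsulfanyl)but-3-en-2-one; 2 icosanoyl chloride
Product: 4 1,1-bis(methylsulfanyl)tetracos-1-ene-3,5-dione, via lithium dienolate 3 (not isolated)
Conditions: 1 (2.0 equiv), LiN(SiMe3)2 (2.05 equiv), THF, −78 °C; 2 (1.0 equiv), −78 to 0 °C; 1 M HCl
Reagents that add atoms: none
Why: Claisen-type C-acylation of a ketone lithium enolate by an acid chloride: the acetyl methyl is the only enolisable site of 1, the second equivalent of enolate takes up the acidic proton of 4 as it forms, and at −78 °C the ketene dithioacetal end should be left alone; the new bond is C2–C3 of the target.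

Step 2
Reactants: 4 1,1-bis(methylsulfanyl)tetracos-1-ene-3,5-dione
Product: 5 2-(methylsulfanyl)-6-nonadecyl-4H-pyran-4-one
Conditions: CF3CO2H (20 mol %), toluene, 80 °C, N2 sweep
Reagents that add atoms: none
Why: Acid-catalysed 6-endo oxa-conjugate addition of the enol oxygen on C2 to the bis(methylsulfanyl) carbon followed by loss of methanethiol (addition–elimination on an α-oxo ketene dithioacetal) is the usual closure of 3,5-dioxo ketene dithioacetals to 2-(methylsulfanyl)-4-pyranones; it closes ring C by the O1–C8a bond and leaves one methylsulfanyl group on C8a as leaving group.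

Step 3
Reactants: 5 2-(methylsulfanyl)-6-nonadecyl-4H-pyran-4-one; 6 methyl 2-methyl-3-oxopentanoate
Product: 8 methyl 2-methyl-4-(6-nonadecyl-4-oxo-4H-pyran-2-yl)-3-oxopentanoate, via keto ester dianion 7 (not isolated)
Conditions: 6 (2.4 equiv), NaH (2.4 equiv), THF, 0 °C; n-BuLi (2.4 equiv), 0 °C; 5, −78 to 20 °C; 1 M HCl
Reagents that add atoms: none
Why: Conjugate addition–elimination (vinylic substitution) of the γ-carbanion of the Weiler dianion at the methylsulfanyl-bearing carbon of the cyclic α-oxo ketene O,S-acetal 5 forms C8–C8a: loss of thiolate is irreversible whereas aldol-type addition to the vinylogous-ester carbonyl C4 can revert, the excess dianion takes up the acidic proton of 8, and the new stereocentre at C8 (like the one at C6) is formed without control and is erased in step 4.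

Step 4
Reactants: 8 methyl 2-methyl-4-(6-nonadecyl-4-oxo-4H-pyran-2-yl)-3-oxopentanoate
Product: 9 5,7-dihydroxy-6,8-dimethyl-2-nonadecylchromen-4-one
Conditions: DBU (4 equiv), toluene, 100 °C; then 1 M HCl
Reagents that add atoms: none
Why: DBU removes the doubly activated C8–H (α to the C7 ketone and vinylogous to the pyranone carbonyl) in equilibrium with the keto ester C6–H, and the extended enolate attacks the methyl ester carbon C5 through its ring carbon C4a; loss of methoxide and two enolisations make ring A aromatic. The closest known reaction type is the biomimetic Claisen (Dieckmann-type) cyclisation of 3,5,7-triketo and tetraketo esters, free or masked as pyranones, to acylphloroglucinols and 5,7-dihydroxychromones. Ring A closes in a 6-(enolexo)-exo-trig mode, while ring C is already present and should not be opened by the non-nucleophilic base. No stereocentre is created, and the two sp3 centres of 8 (C6 and C8) are erased as they become aromatic carbons. The selectivity needed is C-acylation at C4a in preference to aldol folding or lactonisation, and the pyranone secures it: with O1, C2 and C4 locked in ring C no ketone is free for an aldol mode, no hydroxyl or enol oxygen can reach the ester through a five- or six-membered ring, and C4a is the only nucleophilic carbon six atoms from C5. Because ring A is symmetric about the C4a–C7 axis, the oxygen already fixed on C8a is correctly placed whichever ortho carbon it sits on, so no regiochemical choice remains.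

**Compound list**

1 | 4,4-bis(methylsulfanyl)but-3-en-2-one | CC(=O)C=C(SC)SC | starting material
2 | icosanoyl chloride | CCCCCCCCCCCCCCCCCCCC(Cl)=O | starting material
3 | lithium 4,4-bis(methylsulfanyl)buta-1,3-dien-2-olate | [Li]OC(=C)C=C(SC)SC | intermediate
4 | 1,1-bis(methylsulfanyl)tetracos-1-ene-3,5-dione (largely enolised) | CCCCCCCCCCCCCCCCCCCC(=O)CC(=O)C=C(SC)SC | intermediate
5 | 2-(methylsulfanyl)-6-nonadecyl-4H-pyran-4-one | CCCCCCCCCCCCCCCCCCCc1cc(=O)cc(SC)o1 | intermediate
6 | methyl 2-methyl-3-oxopentanoate (racemic) | CCC(=O)C(C)C(=O)OC | starting material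
7 | lithium sodium 1-methoxy-2-methylpenta-1,3-diene-1,3-diolate (dianion of 6, enolate geometry not defined) | [Li+].[Na+].CC=C([O-])C(C)=C([O-])OC | intermediate
8 | methyl 2-methyl-4-(6-nonadecyl-4-oxo-4H-pyran-2-yl)-3-oxopentanoate (mixture of diastereomers) | CCCCCCCCCCCCCCCCCCCc1cc(=O)cc(o1)C(C)C(=O)C(C)C(=O)OC | intermediate
9 | 5,7-dihydroxy-6,8-dimethyl-2-nonadecylchromen-4-one | CCCCCCCCCCCCCCCCCCCc1cc(=O)c2c(O)c(C)c(O)c(C)c2o1 | target

**Step count and risks**

Total step count: 4. Longest linear sequence: 4 steps (1 to 4 to 5 to 8 to 9).

Steps most likely to fail: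

Step 4. Under base the keto ester end may stay enolised, so that its carbonyl loses electrophilicity and ring closure stalls, or the C7 ketone may be cleaved by retro-Claisen attack. The fallback replaces the anionic condensation by a neutral pericyclic sequence and sets out from 8. Heating 8 in diphenyl ether at about 200 °C under a nitrogen sweep should expel methanol from the enol form of the keto ester and give the acylketene 2-methyl-4-(6-nonadecyl-4-oxo-4H-pyran-2-yl)-3-oxopent-1-en-1-one F1. Its C7 enol is a dienylketene (C4a=C8a, C8=C7, C6=C5=O). This should close by 6π-electrocyclisation between C4a and C5 and tautomerise to the phenol, coming back to the route at 9.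

Step 3. The dianion may add to the C4 carbonyl of 5, may deprotonate the α-methylene of the nonadecyl chain, or may attack the alkyl-bearing carbon C2 with ring opening. The fallback sets out from 5 and 6 and activates the pyranone as a cation, which blocks C4. Dianion 7 is quenched with Me3SiCl to 1-methoxy-2-methyl-1,3-bis(trimethylsilyloxy)penta-1,3-diene F2. Pyranone 5 is converted by Me3SiOTf in CH2Cl2 into 2-(methylsulfanyl)-6-nonadecyl-4-(trimethylsilyloxy)pyrylium triflate F3. The terminal carbon of F2 should then add to the methylsulfanyl-bearing carbon of F3. The reaction type is the silyl-triflate-mediated addition of 1,3-bis(silyloxy)dienes to chromones through 4-silyloxypyrylium ions. Loss of the sulfur group and aqueous work-up come back to the route at 8.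

Step 1. The dienolate may be acylated on oxygen, or may add in a Michael fashion to the ketene dithioacetal of a second molecule. The fallback sets out from 2, changes the leaving group on the pyranone to methoxy and makes the ring through a 2-pyranone. Chloride 2 acylates the dianion of methyl acetoacetate (NaH, then n-BuLi, THF) to methyl 3,5-dioxotetracosanoate F4. DBU in toluene lactonises it to 4-hydroxy-6-nonadecyl-2H-pyran-2-one F5. MeOTf in CH2Cl2 methylates the lactone carbonyl oxygen to 2-methoxy-6-nonadecyl-4H-pyran-4-one F6. This takes the place of 5 under the conditions of step 3, with methoxide as leaving group, and comes back to the route at 8.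

Further compounds
F1 | step 4 | 2-methyl-4-(6-nonadecyl-4-oxo-4H-pyran-2-yl)-3-oxopent-1-en-1-one | CCCCCCCCCCCCCCCCCCCc1cc(=O)cc(o1)C(C)C(=O)C(C)=C=O
F2 | step 3 | 1-methoxy-2-methyl-1,3-bis(trimethylsilyloxy)penta-1,3-diene | COC(O[Si](C)(C)C)=C(C)C(O[Si](C)(C)C)=CC
F3 | step 3 | 2-(methylsulfanyl)-6-nonadecyl-4-(trimethylsilyloxy)pyrylium triflate | CCCCCCCCCCCCCCCCCCCc1cc(O[Si](C)(C)C)cc(SC)[o+]1.[O-]S(=O)(=O)C(F)(F)F
F4 | step 1 | methyl 3,5-dioxotetracosanoate | CCCCCCCCCCCCCCCCCCCC(=O)CC(=O)CC(=O)OC
F5 | step 1 | 4-hydroxy-6-nonadecyl-2H-pyran-2-one | CCCCCCCCCCCCCCCCCCCc1cc(O)cc(=O)o1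
F6 | step 1 | 2-methoxy-6-nonadecyl-4H-pyran-4-one | CCCCCCCCCCCCCCCCCCCc1cc(=O)cc(OC)o1
A1 | direct plan | 1,3,5-trimethoxybenzene | COc1cc(OC)cc(OC)c1
A2 | direct plan | 2-iodo-1,3,5-trimethoxy-4,6-dimethylbenzene | COc1c(C)c(OC)c(C)c(OC)c1I
A3 | direct plan | henicos-1-yne | CCCCCCCCCCCCCCCCCCCC#C
A4 | direct plan | 1-(2,4,6-trimethoxy-3,5-dimethylphenyl)docos-2-yn-1-one | CCCCCCCCCCCCCCCCCCCC#CC(=O)c1c(OC)c(C)c(OC)c(C)c1OC
A5 | direct plan | (E)-3-(diethylamino)-1-(2,4,6-trimethoxy-3,5-dimethylphenyl)docos-2-en-1-one | CCN(CC)/C(CCCCCCCCCCCCCCCCCCC)=C/C(=O)c1c(OC)c(C)c(OC)c(C)c1OC
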